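**Retrosynthetic overview**
- Target ⇐ hydrogenolysis of one benzyl ether and one diphenylmethylene ketal ⇐ LiAlH4 opening of a trans-fused 1-aryltetralin γ-lactone.
- Carbocyclic ring (C1–C8a bond) ⇐ Friedel–Crafts closure of a benzylic cation onto ring A of an α-(aryl-hydroxymethyl)-β-(arylmethyl)-γ-butyrolactone.
- Key fragment union (C1–C2 bond) ⇐ intermolecular aldol of the lithium enolate of an (R)-β-(arylmethyl)-γ-butyrolactone with O-benzylvanillin.
- (R)-Lactone ⇐ Evans alkylation of a mono-tert-butyl succinate imide with the ring A benzylic bromide, which comes from methyl gallate.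
- Ring order: both arenes are bought; the lactone ring is made first, the tetralin ring second, and the lactone is opened last.

Assumption: tetralin numbering is used for late compounds (C1 carries the pendant aryl, C2 and C3 the one-carbon groups, C4 is the benzylic CH2, ring A carries oxygen at C6, C7 and C8); the target is then the all-trans (1S,2R,3R) isomer.

**Route**

Step 1
Reactants: 1 methyl gallate (methyl 3,4,5-trihydroxybenzoate)
Product: 2 methyl 7-hydroxy-2,2-diphenyl-1,3-benzodioxole-5-carboxylate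
Conditions: Ph2CCl2 (1.2 equiv), neat, 170–180 °C, 30 min
Reagents that add atoms: dichlorodiphenylmethane, ClC(Cl)(c1ccccc1)c1ccccc1
Why: Cyclic ketal formation with the gem-dichloride takes one vicinal OH pair; the two possible pairs are equivalent by symmetry and the third OH cannot react further, so one mono-ketal results.

Step 2
Reactants: 2 methyl 7-hydroxy-2,2-diphenyl-1,3-benzodioxole-5-carboxylate
Product: 3 methyl 7-methoxy-2,2-diphenyl-1,3-benzodioxole-5-carboxylate
Conditions: MeI (1.5 equiv), K2CO3 (2 equiv), DMF, rt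
Reagents that add atoms: iodomethane, CI
Why: Williamson O-methylation of the only free phenol fixes the methyl ether that ends up at C6 of the target.

Step 3
Reactants: 3 methyl 7-methoxy-2,2-diphenyl-1,3-benzodioxole-5-carboxylate
Product: 4 (7-methoxy-2,2-diphenyl-1,3-benzodioxol-5-yl)methanol
Conditions: LiAlH4 (1.1 equiv), THF, 0 °C to rt; aq. NaOH work-up
Reagents that add atoms: none
Why: Hydride reduction of the ester to the benzylic alcohol; the ketal and aryl ethers are inert to LiAlH4.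

Step 4
Reactants: 4 (7-methoxy-2,2-diphenyl-1,3-benzodioxol-5-yl)methanol
Product: 5 6-(bromomethyl)-4-methoxy-2,2-diphenyl-1,3-benzodioxole
Conditions: PBr3 (0.4 equiv), CH2Cl2, 0 °C, 30 min; used at once
Reagents that add atoms: phosphorus tribromide, BrP(Br)Br
Why: Bromination of the benzylic alcohol through its phosphite ester (nucleophilic substitution) under anhydrous conditions that the ketal tolerates.

Step 5
Reactants: 6 (4R)-4-benzyl-1,3-oxazolidin-2-one; 7 4-tert-butoxy-4-oxobutanoic acid (mono-tert-butyl succinate)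
Product: 9 tert-butyl 4-[(4R)-4-benzyl-2-oxo-1,3-oxazolidin-3-yl]-4-oxobutanoate, via mixed pivalic anhydride 8 (not isolated)
Conditions: t-BuCOCl (1.05 equiv), Et3N (2.5 equiv), THF, −20 °C, 1 h; then LiCl (1.1 equiv), 6, −20 °C to rt
Reagents that add atoms: none
Why: N-acylation of the Evans auxiliary through the mixed anhydride, which is attacked at its unhindered succinyl carbonyl.

Step 6
Reactants: 9 tert-butyl 4-[(4R)-4-benzyl-2-oxo-1,3-oxazolidin-3-yl]-4-oxobutanoate; 5 6-(bromomethyl)-4-methoxy-2,2-diphenyl-1,3-benzodioxole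
Product: 11 tert-butyl (3R)-4-[(4R)-4-benzyl-2-oxo-1,3-oxazolidin-3-yl]-3-[(7-methoxy-2,2-diphenyl-1,3-benzodioxol-5-yl)methyl]-4-oxobutanoate, via sodium enolate 10 (not isolated)
Conditions: NaN(SiMe3)2 (1.05 equiv), THF, −78 °C, 45 min; then 5 (1.2 equiv), −78 to −30 °C
Reagents that add atoms: none
Why: Evans asymmetric alkylation; the chelated Z-enolate of the more acidic imide α-CH2 is benzylated on the face opposite the auxiliary benzyl group, which sets the (3R) centre (typically ≥95:5 dr).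

Step 7
Reactants: 11 tert-butyl (3R)-4-[(4R)-4-benzyl-2-oxo-1,3-oxazolidin-3-yl]-3-[(7-methoxy-2,2-diphenyl-1,3-benzodioxol-5-yl)methyl]-4-oxobutanoate
Product: 12 tert-butyl (3R)-4-hydroxy-3-[(7-methoxy-2,2-diphenyl-1,3-benzodioxol-5-yl)methyl]butanoate
Conditions: LiBH4 (1.5 equiv), H2O (1.5 equiv), Et2O–THF, 0 °C, 2 h; aq. NaOH work-up
Reagents that add atoms: none
Why: Chemoselective borohydride reduction of the exocyclic imide carbonyl releases the auxiliary and leaves the hindered tert-butyl ester and the stereocentre untouched.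

Step 8
Reactants: 12 tert-butyl (3R)-4-hydroxy-3-[(7-methoxy-2,2-diphenyl-1,3-benzodioxol-5-yl)methyl]butanoate
Product: 13 (4R)-4-[(7-methoxy-2,2-diphenyl-1,3-benzodioxol-5-yl)methyl]oxolan-2-one
Conditions: pTsOH·H2O (0.1 equiv), toluene, 60 °C, 2 h
Reagents that add atoms: none
Why: Acid-catalysed lactonisation (intramolecular transesterification) closes the five-membered lactone without affecting the stereocentre.

Step 9
Reactants: 13 (4R)-4-[(7-methoxy-2,2-diphenyl-1,3-benzodioxol-5-yl)methyl]oxolan-2-one; 14 4-benzyloxy-3-methoxybenzaldehyde (O-benzylvanillin)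
Product: 16 (3S,4R)-3-[(4-benzyloxy-3-methoxyphenyl)(hydroxy)methyl]-4-[(7-methoxy-2,2-diphenyl-1,3-benzodioxol-5-yl)methyl]oxolan-2-one (both carbinol epimers), via lithium enolate 15 (not isolated)
Conditions: LiN(SiMe3)2 (1.1 equiv), THF, −78 °C, 1 h; then 14 (1.2 equiv), −78 °C, 2 h; AcOH quench at −78 °C
Reagents that add atoms: none
Why: Intermolecular aldol addition; the enolate is attacked anti to the C4 substituent, giving the 3,4-trans lactone, and the carbinol epimer mixture is harmless because that centre is ionised in the next step.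

Step 10
Reactants: 16 (3S,4R)-3-[(4-benzyloxy-3-methoxyphenyl)(hydroxy)methyl]-4-[(7-methoxy-2,2-diphenyl-1,3-benzodioxol-5-yl)methyl]oxolan-2-one
Product: 17 (1S,2R,3R)-1-(4-benzyloxy-3-methoxyphenyl)-3-(hydroxymethyl)-6-methoxy-7,8-(diphenylmethylenedioxy)-1,2,3,4-tetrahydronaphthalene-2-carboxylic acid γ-lactone (trans-fused aryltetralin lactone)
Conditions: CF3CO2H (10 equiv), CH2Cl2, 0 °C to rt, 2 h
Reagents that add atoms: none
Why: Intramolecular Friedel–Crafts alkylation by the p-alkoxybenzylic cation; ring A is expected to react para to its methoxy group at the CH next to the tied-back dioxole oxygen (attack ortho to OMe would twist that group out of conjugation), and a chair-like transition state puts the aryl group pseudo-equatorial, giving 1,2-trans on the existing 2,3-trans lactone.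

Step 11
Reactants: 17 trans-fused aryltetralin lactone
Product: 18 [(1S,2R,3R)-1-(4-benzyloxy-3-methoxyphenyl)-6-methoxy-7,8-(diphenylmethylenedioxy)-1,2,3,4-tetrahydronaphthalene-2,3-diyl]dimethanol
Conditions: LiAlH4 (2.5 equiv), THF, 0 °C, 1 h; aq. NaOH work-up
Reagents that add atoms: none
Why: Hydride reduction of the lactone to the diol is fast at 0 °C, so C2 does not epimerise and the three stereocentres are kept.

Step 12
Reactants: 18 protected diol
Product: 19 (6R,7R,8S)-8-(4-hydroxy-3-methoxyphenyl)-6,7-bis(hydroxymethyl)-3-methoxy-5,6,7,8-tetrahydronaphthalene-1,2-diol (target)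
Conditions: H2 (1 atm), Pd(OH)2/C, THF–MeOH 1:1, rt, 12 h; filtered under argon
Reagents that add atoms: none
Why: Catalytic hydrogenolysis cleaves the benzyl ether and the diphenylmethylene ketal (all benzylic C–O bonds) under neutral conditions; no stereocentre bears a benzylic C–O bond, so none is touched.

**Compound list**
1 | methyl gallate | COC(=O)c1cc(O)c(O)c(O)c1 | starting material
2 | methyl 7-hydroxy-2,2-diphenyl-1,3-benzodioxole-5-carboxylate | COC(=O)c1cc(O)c2OC(c3ccccc3)(c3ccccc3)Oc2c1 | intermediate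
3 | methyl 7-methoxy-2,2-diphenyl-1,3-benzodioxole-5-carboxylate | COC(=O)c1cc(OC)c2OC(c3ccccc3)(c3ccccc3)Oc2c1 | intermediate
4 | (7-methoxy-2,2-diphenyl-1,3-benzodioxol-5-yl)methanol | OCc1cc(OC)c2OC(c3ccccc3)(c3ccccc3)Oc2c1 | intermediate
5 | 6-(bromomethyl)-4-methoxy-2,2-diphenyl-1,3-benzodioxole | BrCc1cc(OC)c2OC(c3ccccc3)(c3ccccc3)Oc2c1 | intermediate
6 | (4R)-4-benzyl-1,3-oxazolidin-2-one | O=C1N[C@H](Cc2ccccc2)CO1 | starting material
7 | 4-tert-butoxy-4-oxobutanoic acid | CC(C)(C)OC(=O)CCC(O)=O | starting material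
8 | 4-tert-butoxy-4-oxobutanoic 2,2-dimethylpropanoic anhydride (mixed pivalic anhydride) | CC(C)(C)OC(=O)CCC(=O)OC(=O)C(C)(C)C | intermediate
9 | tert-butyl 4-[(4R)-4-benzyl-2-oxo-1,3-oxazolidin-3-yl]-4-oxobutanoate | CC(C)(C)OC(=O)CCC(=O)N1[C@H](Cc2ccccc2)COC1=O | intermediate
10 | sodium (Z)-enolate of 9 | [Na+].[O-]/C(=C\CC(=O)OC(C)(C)C)N1[C@H](Cc2ccccc2)COC1=O | intermediate
11 | tert-butyl (3R)-4-[(4R)-4-benzyl-2-oxo-1,3-oxazolidin-3-yl]-3-[(7-methoxy-2,2-diphenyl-1,3-benzodioxol-5-yl)methyl]-4-oxobutanoate | CC(C)(C)OC(=O)C[C@@H](Cc1cc(OC)c2OC(c3ccccc3)(c3ccccc3)Oc2c1)C(=O)N1[C@H](Cc2ccccc2)COC1=O | intermediate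
12 | tert-butyl (3R)-4-hydroxy-3-[(7-methoxy-2,2-diphenyl-1,3-benzodioxol-5-yl)methyl]butanoate | CC(C)(C)OC(=O)C[C@@H](Cc1cc(OC)c2OC(c3ccccc3)(c3ccccc3)Oc2c1)CO | intermediate
13 | (4R)-4-[(7-methoxy-2,2-diphenyl-1,3-benzodioxol-5-yl)methyl]oxolan-2-one | O=C1C[C@@H](Cc2cc(OC)c3OC(c4ccccc4)(c4ccccc4)Oc3c2)CO1 | intermediate
14 | 4-benzyloxy-3-methoxybenzaldehyde | COc1cc(C=O)ccc1OCc1ccccc1 | starting material
15 | lithium enolate of 13 | [Li+].[O-]C1=C[C@@H](Cc2cc(OC)c3OC(c4ccccc4)(c4ccccc4)Oc3c2)CO1 | intermediate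
16 | (3S,4R)-3-[(4-benzyloxy-3-methoxyphenyl)(hydroxy)methyl]-4-[(7-methoxy-2,2-diphenyl-1,3-benzodioxol-5-yl)methyl]oxolan-2-one, carbinol epimers | O=C1OC[C@H](Cc2cc(OC)c3OC(c4ccccc4)(c4ccccc4)Oc3c2)[C@H]1C(O)c1ccc(OCc2ccccc2)c(OC)c1 | intermediate
17 | (1S,2R,3R)-1-(4-benzyloxy-3-methoxyphenyl)-3-(hydroxymethyl)-6-methoxy-7,8-(diphenylmethylenedioxy)-1,2,3,4-tetrahydronaphthalene-2-carboxylic acid γ-lactone | COc1cc([C@H]2c3c(cc(OC)c4OC(c5ccccc5)(c5ccccc5)Oc43)C[C@H]3COC(=O)[C@H]23)ccc1OCc1ccccc1 | intermediate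
18 | [(1S,2R,3R)-1-(4-benzyloxy-3-methoxyphenyl)-6-methoxy-7,8-(diphenylmethylenedioxy)-1,2,3,4-tetrahydronaphthalene-2,3-diyl]dimethanol | COc1cc([C@H]2c3c(cc(OC)c4OC(c5ccccc5)(c5ccccc5)Oc43)C[C@@H](CO)[C@@H]2CO)ccc1OCc1ccccc1 | intermediate
19 | (6R,7R,8S)-8-(4-hydroxy-3-methoxyphenyl)-6,7-bis(hydroxymethyl)-3-methoxy-5,6,7,8-tetrahydronaphthalene-1,2-diol | COc1cc([C@H]2c3c(cc(OC)c(O)c3O)C[C@@H](CO)[C@@H]2CO)ccc1O | target

**Summary**
Total step count: 12. Longest linear sequence: 11 steps (1 → 2 → 3 → 4 → 5 → 11 → 12 → 13 → 16 → 17 → 18 → 19); step 5 is a one-step side branch.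

**Steps most likely to fail**

Step 10 (Friedel–Crafts closure). Ring A has two free CH positions, and only closure next to the dioxole oxygen gives the target pattern. The preference for that position is argued by analogy and depends on the ketal staying on until the ring has closed; acid may also cleave the ketal or cause elimination to the benzylidene lactone. The regiochemistry should be confirmed by NOE between the remaining aromatic H of ring A and both the OMe and the C4 methylene. Fallback: cyclise at the diol oxidation level, where there is no trans-lactone strain and a much milder acid suffices, so the ketal stays intact. Setting out from 16, LiAlH4 in THF at 0 °C gives the triol (2R,3R)-2-[(4-benzyloxy-3-methoxyphenyl)(hydroxy)methyl]-3-[(7-methoxy-2,2-diphenyl-1,3-benzodioxol-5-yl)methyl]butane-1,4-diol F1. Camphorsulfonic acid (0.2 equiv) in CH2Cl2 at rt first traps the benzylic cation on the C4 hydroxyl to give the lariciresinol-type tetrahydrofuran [(3R,4R)-2-(4-benzyloxy-3-methoxyphenyl)-4-[(7-methoxy-2,2-diphenyl-1,3-benzodioxol-5-yl)methyl]oxolan-3-yl]methanol F2. Its benzylic ether re-ionises under the same conditions until the irreversible aryl closure drains it to diol 18, where the route is rejoined (step 11 is skipped).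

Step 6 (Evans alkylation). The succinate imide enolate is less reactive than a simple propionimide enolate and the electron-rich bromide 5 is labile, so conversion or selectivity may be poor. Fallback: swap the roles of nucleophile and electrophile. Setting out from 5, alkylation of diethyl malonate (NaH, THF) gives diethyl 2-[(7-methoxy-2,2-diphenyl-1,3-benzodioxol-5-yl)methyl]propanedioate F3. KOH in EtOH–H2O, then HCl, gives 2-[(7-methoxy-2,2-diphenyl-1,3-benzodioxol-5-yl)methyl]propanedioic acid F4, which is decarboxylated in pyridine at 100 °C to 3-(7-methoxy-2,2-diphenyl-1,3-benzodioxol-5-yl)propanoic acid F5. Coupling with commercial (4S)-4-benzyl-1,3-oxazolidin-2-one (DCC, DMAP, CH2Cl2) gives (4S)-4-benzyl-3-[3-(7-methoxy-2,2-diphenyl-1,3-benzodioxol-5-yl)propanoyl]-1,3-oxazolidin-2-one F6. NaN(SiMe3)2 in THF at −78 °C forms its sodium (Z)-enolate F7, and tert-butyl bromoacetate then gives tert-butyl (3R)-4-[(4S)-4-benzyl-2-oxo-1,3-oxazolidin-3-yl]-3-[(7-methoxy-2,2-diphenyl-1,3-benzodioxol-5-yl)methyl]-4-oxobutanoate F8. The opposite auxiliary with the swapped partners sets the same (3R) centre, and LiBH4 as in step 7 delivers hydroxy ester 12, where the route is rejoined.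

Step 12 (global hydrogenolysis). The diphenylmethylene ketal can be slow to hydrogenolyse and the free catechol product is air-sensitive, so prolonged reaction may give incomplete deprotection or oxidised material. Fallback: remove the ketal hydrolytically first. Setting out from 18, 1 M HCl in THF–MeOH at 50 °C gives (6R,7R,8S)-8-(4-benzyloxy-3-methoxyphenyl)-6,7-bis(hydroxymethyl)-3-methoxy-5,6,7,8-tetrahydronaphthalene-1,2-diol F9. A short hydrogenolysis of the remaining benzyl ether (H2, Pd/C, MeOH, rt) then gives 19.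

**Further compounds**
F1 | step 10 | (2R,3R)-2-[(4-benzyloxy-3-methoxyphenyl)(hydroxy)methyl]-3-[(7-methoxy-2,2-diphenyl-1,3-benzodioxol-5-yl)methyl]butane-1,4-diol | OC[C@H](Cc1cc(OC)c2OC(c3ccccc3)(c3ccccc3)Oc2c1)[C@H](CO)C(O)c1ccc(OCc2ccccc2)c(OC)c1
F2 | step 10 | [(3R,4R)-2-(4-benzyloxy-3-methoxyphenyl)-4-[(7-methoxy-2,2-diphenyl-1,3-benzodioxol-5-yl)methyl]oxolan-3-yl]methanol | OC[C@H]1[C@@H](Cc2cc(OC)c3OC(c4ccccc4)(c4ccccc4)Oc3c2)COC1c1ccc(OCc2ccccc2)c(OC)c1
F3 | step 6 | diethyl 2-[(7-methoxy-2,2-diphenyl-1,3-benzodioxol-5-yl)methyl]propanedioate | CCOC(=O)C(Cc1cc(OC)c2OC(c3ccccc3)(c3ccccc3)Oc2c1)C(=O)OCC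
F4 | step 6 | 2-[(7-methoxy-2,2-diphenyl-1,3-benzodioxol-5-yl)methyl]propanedioic acid | OC(=O)C(Cc1cc(OC)c2OC(c3ccccc3)(c3ccccc3)Oc2c1)C(O)=O
F5 | step 6 | 3-(7-methoxy-2,2-diphenyl-1,3-benzodioxol-5-yl)propanoic acid | OC(=O)CCc1cc(OC)c2OC(c3ccccc3)(c3ccccc3)Oc2c1
F6 | step 6 | (4S)-4-benzyl-3-[3-(7-methoxy-2,2-diphenyl-1,3-benzodioxol-5-yl)propanoyl]-1,3-oxazolidin-2-one | O=C(CCc1cc(OC)c2OC(c3ccccc3)(c3ccccc3)Oc2c1)N1[C@@H](Cc2ccccc2)COC1=O
F7 | step 6 | sodium (Z)-enolate of F6 | [Na+].[O-]/C(=C\Cc1cc(OC)c2OC(c3ccccc3)(c3ccccc3)Oc2c1)N1[C@@H](Cc2ccccc2)COC1=O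
F8 | step 6 | tert-butyl (3R)-4-[(4S)-4-benzyl-2-oxo-1,3-oxazolidin-3-yl]-3-[(7-methoxy-2,2-diphenyl-1,3-benzodioxol-5-yl)methyl]-4-oxobutanoate | CC(C)(C)OC(=O)C[C@@H](Cc1cc(OC)c2OC(c3ccccc3)(c3ccccc3)Oc2c1)C(=O)N1[C@@H](Cc2ccccc2)COC1=O
F9 | step 12 | (6R,7R,8S)-8-(4-benzyloxy-3-methoxyphenyl)-6,7-bis(hydroxymethyl)-3-methoxy-5,6,7,8-tetrahydronaphthalene-1,2-diol | COc1cc([C@H]2c3c(cc(OC)c(O)c3O)C[C@@H](CO)[C@@H]2CO)ccc1OCc1ccccc1
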